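**Plan**

1. Retrosynthesis: cut (a) the bond from ring carbon C4 to the 4-methylpent-3-enyl chain (Negishi coupling of an enol triflate), (b) the ring bond C2–C3 (aldol-type closure; C3 is the methyl carbon of a methyl ketone, C2 a masked aldehyde carbon), (c) the C6–phenyl bond (rhodium-catalysed 1,4-addition), (d) the C5=C6 bond of an enone precursor (Wittig), and last the substituents of the benzene ring.
2. Enabling feature: the aryl ketone has a free OH ortho to it (the oxygen on C4 of the benzoate ring). The unit O–aryl–C(=O)–C1–C2 can therefore be carried as O1–C8a–C4a–C4–C3–C2 of a 4H-chromen-4-one. Its C2 is a masked aldehyde carbon lying 1,5 to the side-chain ketone carbon (later C4), the pattern of a Robinson-type closure.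
3. Forward order: the benzene ring is fully substituted first (steps 1–5) and the pyranone ring is fused onto it (step 6). The side chain and the phenyl group follow (steps 7–8). The cyclohexene ring is then closed through the C2–C3 bond while the pyranone ring opens (step 9). The chain is attached at C4 (steps 10–12) and the phenols are freed (step 13).
4. Stereochemistry: C6 comes from catalyst control in the Hayashi–Miyaura step ((R)-BINAP). C1 is epimerisable and is set trans to phenyl under thermodynamic control in step 9, so both C1 epimers converge on the (1R,6R) series.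

Key step: step 9

Remark: locants C1 to C6 are those of the cyclohexene ring of the target (C1 carries the aroyl group, C2 is CH2, C3=C4 is the double bond, C6 carries phenyl); compounds 1, 10, 12 and 19 are taken as purchased.

**Route**

Step 1
Reactants: 1 5-methoxybenzene-1,3-diol
Product: 2 1-methoxy-3,5-bis(methoxymethoxy)benzene
Conditions: MOMCl, i-Pr2NEt, CH2Cl2, 0 °C to rt
Reagents that add atoms: chloromethyl methyl ether (MOMCl), COCCl
Why: Both phenols are alkylated by the chloromethyl ether (Williamson-type O-alkylation), which gives the two acetal ethers that direct the lithiations of steps 2 and 3.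

Step 2
Reactants: 2 1-methoxy-3,5-bis(methoxymethoxy)benzene
Product: 4 5-methoxy-1,3-bis(methoxymethoxy)-2-methylbenzene, via aryllithium 3 (not isolated)
Conditions: n-BuLi, THF, 0 °C; then MeI, −78 °C to rt
Reagents that add atoms: iodomethane, CI
Why: Directed ortho-metalation should take place at the ring carbon between the two OCH2OCH3 groups, where two chelating directing groups cooperate, and the aryllithium is methylated by SN2 on MeI.

Step 3
Reactants: 4 5-methoxy-1,3-bis(methoxymethoxy)-2-methylbenzene
Product: 6 methyl 6-methoxy-2,4-bis(methoxymethoxy)-3-methylbenzoate, via aryllithium 5 (not isolated)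
Conditions: n-BuLi, TMEDA, THF, −20 °C; then ClCO2Me, −78 °C
Reagents that add atoms: methyl chloroformate, COC(=O)Cl
Why: A second directed ortho-metalation can only take one of the two symmetry-equivalent CH positions between OCH2OCH3 and OCH3, and acylation of the aryllithium with the chloroformate gives the benzoate.

Step 4
Reactants: 6 methyl 6-methoxy-2,4-bis(methoxymethoxy)-3-methylbenzoate
Product: 7 methyl 2,4-dihydroxy-6-methoxy-3-methylbenzoate
Conditions: HCl (cat.), MeOH, 50 °C
Reagents that add atoms: none
Why: Acid-catalysed acetal exchange with methanol removes both methoxymethyl ethers while the aryl methyl ether and the ester are inert.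

Step 5
Reactants: 7 methyl 2,4-dihydroxy-6-methoxy-3-methylbenzoate
Product: 8 methyl 3-acetyl-4,6-dihydroxy-2-methoxy-5-methylbenzoate
Conditions: Ac2O, CF3SO3H (20 mol %), MeNO2, 0 to 50 °C
Reagents that add atoms: acetic anhydride, CC(=O)OC(C)=O
Why: Friedel–Crafts C-acetylation (any O-acetate returning by Fries rearrangement under the same acid) can only occur at the single free ring carbon, which is ortho and para to the three oxygen substituents.

Step 6
Reactants: 8 methyl 3-acetyl-4,6-dihydroxy-2-methoxy-5-methylbenzoate
Product: 9 methyl 3-formyl-7-hydroxy-5-methoxy-8-methyl-4-oxo-4H-chromene-6-carboxylate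
Conditions: POCl3, DMF, 0 to 55 °C; then H2O
Reagents that add atoms: N,N-dimethylformamide, CN(C)C=O; water, O
Why: Vilsmeier–Haack reaction of the ortho-hydroxyacetophenone: the methyl group is formylated twice and the phenol oxygen ortho to the ketone (the other ortho position carries OCH3) closes the 4H-pyran-4-one ring, so that C1 and C2 of the future cyclohexene are stored as C3 and C2 of a 3-formylchromone.

Step 7
Reactants: 9 methyl 3-formyl-7-hydroxy-5-methoxy-8-methyl-4-oxo-4H-chromene-6-carboxylate; 10 1-(triphenyl-λ5-phosphanylidene)propan-2-one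
Product: 11 methyl 7-hydroxy-5-methoxy-8-methyl-4-oxo-3-[(1E)-3-oxobut-1-en-1-yl]-4H-chromene-6-carboxylate
Conditions: toluene, 80 °C
Reagents that add atoms: none
Why: Wittig olefination of the aldehyde by the stabilised ylide should give the (E)-enone, since the pyranone and ester carbonyl groups do not react with a stabilised ylide.

Step 8
Reactants: 11 methyl 7-hydroxy-5-methoxy-8-methyl-4-oxo-3-[(1E)-3-oxobut-1-en-1-yl]-4H-chromene-6-carboxylate; 12 phenylboronic acid
Product: 13 methyl 7-hydroxy-5-methoxy-8-methyl-4-oxo-3-[(1S)-3-oxo-1-phenylbutyl]-4H-chromene-6-carboxylate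
Conditions: Rh(acac)(C2H4)2 (3 mol %), (R)-BINAP, dioxane/H2O (10:1), 90 °C
Reagents that add atoms: none
Why: Hayashi–Miyaura rhodium-catalysed asymmetric 1,4-addition: phenylrhodium carbometalates the s-cis enone on the face left open by the (R)-BINAP ligand (the sense expected from the quadrant model for (E)-alk-3-en-2-ones), which sets the benzylic stereocentre (later C6) as S, while the trisubstituted, oxygen-donor-substituted C2=C3 bond of the pyranone is a much poorer acceptor.

Step 9
Reactants: 13 methyl 7-hydroxy-5-methoxy-8-methyl-4-oxo-3-[(1S)-3-oxo-1-phenylbutyl]-4H-chromene-6-carboxylate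
Product: 15 methyl 2,4-dihydroxy-6-methoxy-3-methyl-5-[(1R,6R)-4-oxo-6-phenylcyclohex-2-ene-1-carbonyl]benzoate, via tricyclic Michael adduct 14 (not isolated)
Conditions: pyrrolidine (1.5 equiv), AcOH (1.5 equiv), toluene, 60 °C; then 1 M HCl, THF, rt
Reagents that add atoms: none
Why: Pyrrolidinium acetate turns the methyl ketone into its enamine, whose terminal carbon adds in 1,4-fashion to C2 of the protonated 4H-chromen-4-one, and the chromanone enol so formed (14, as its iminium) expels the aryl oxide by E1cB (retro-oxa-Michael), so that the pyranone ring opens to the free ortho-phenol and hydrolysis leaves the conjugated cyclohexenone; prior opening of the pyranone by the amine to an enaminone would lead to the same product by Mannich-type condensation. The closest known reaction type is the domino Michael/retro-Michael ring transformation of chromones by enamines and 1,3-dicarbonyl carbon nucleophiles, which here plays the part of the aldol condensation of a Robinson annulation with the chromone as a masked β-ketoaldehyde. The carbocycle closes in a 6-endo-trig mode (nucleophilic carbon onto the C2=C3 bond that lies inside the new ring), and the six-membered pyranone is opened in the same operation. The new stereocentre C1 (α to the aryl ketone and γ to the enone) is epimerisable through the dienamine or dienol and should settle trans to the phenyl group at C6, so it is set by thermodynamic control from the centre made in step 8 and both C1 epimers converge. The step needs the methyl rather than the methylene α-carbon to attack and C2 rather than the C4 carbonyl to be attacked: the methylene carbon could only form a four-membered ring, and addition to C2 is made irreversible by ring opening while aldol addition to the cross-conjugated C4 carbonyl is reversible.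

Step 10
Reactants: 15 methyl 2,4-dihydroxy-6-methoxy-3-methyl-5-[(1R,6R)-4-oxo-6-phenylcyclohex-2-ene-1-carbonyl]benzoate
Product: 16 methyl 2-methoxy-4,6-bis(methoxymethoxy)-5-methyl-3-[(1R,6R)-4-oxo-6-phenylcyclohex-2-ene-1-carbonyl]benzoate
Conditions: MOMCl, i-Pr2NEt, CH2Cl2, 0 to 40 °C
Reagents that add atoms: chloromethyl methyl ether (MOMCl), COCCl
Why: O-Alkylation of both phenols removes the acidic OH groups before the hydride and triflation step and prevents the freed ortho-phenol from adding back to the enone (oxa-Michael).

Step 11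
Reactants: 16 methyl 2-methoxy-4,6-bis(methoxymethoxy)-5-methyl-3-[(1R,6R)-4-oxo-6-phenylcyclohex-2-ene-1-carbonyl]benzoate
Product: 18 methyl 2-methoxy-4,6-bis(methoxymethoxy)-5-methyl-3-[(1R,6R)-6-phenyl-4-(trifluoromethanesulfonyloxy)cyclohex-3-ene-1-carbonyl]benzoate, via lithium enolate 17 (not isolated)
Conditions: LiBH(s-Bu)3, THF, −78 °C; then PhNTf2, −78 to 0 °C
Reagents that add atoms: N-phenylbis(trifluoromethanesulfonimide), O=S(=O)(N(c1ccccc1)S(=O)(=O)C(F)(F)F)C(F)(F)F
Why: Conjugate hydride addition to the β-unsubstituted cyclohexenone should give the enolate with the double bond fixed between C3 and C4, and O-sulfonylation with the triflimide traps it as the enol triflate (reductive enol triflate formation); the aryl ketone and the ester are each shielded by two ortho substituents.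

Step 12
Reactants: 18 methyl 2-methoxy-4,6-bis(methoxymethoxy)-5-methyl-3-[(1R,6R)-6-phenyl-4-(trifluoromethanesulfonyloxy)cyclohex-3-ene-1-carbonyl]benzoate; 19 5-bromo-2-methylpent-2-ene
Product: 21 methyl 2-methoxy-4,6-bis(methoxymethoxy)-5-methyl-3-[(1R,6R)-4-(4-methylpent-3-en-1-yl)-6-phenylcyclohex-3-ene-1-carbonyl]benzoate, via bromo(4-methylpent-3-en-1-yl)zinc 20 (not isolated)
Conditions: 19, Zn dust, LiCl, THF, 50 °C; then 18, PdCl2(dppf) (5 mol %), THF, 50 °C
Reagents that add atoms: none
Why: Negishi coupling: oxidative addition of the alkenyl triflate to zerovalent palladium, transmetalation from the alkylzinc bromide and reductive elimination form the C(sp2)–C(sp3) bond with the ring double bond held in place, and the organozinc tolerates the ketone and the ester.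

Step 13
Reactants: 21 methyl 2-methoxy-4,6-bis(methoxymethoxy)-5-methyl-3-[(1R,6R)-4-(4-methylpent-3-en-1-yl)-6-phenylcyclohex-3-ene-1-carbonyl]benzoate
Product: 22 methyl 2,4-dihydroxy-6-methoxy-3-methyl-5-[(1R,6R)-4-(4-methylpent-3-en-1-yl)-6-phenylcyclohex-3-ene-1-carbonyl]benzoate
Conditions: HCl (3 M aq.), MeOH, 40 °C
Reagents that add atoms: none
Why: Acid-catalysed acetal cleavage frees both phenols, which hydrogen-bond to the ketone and the ester; the trans arrangement at C1 and C6 is the thermodynamic one, so acid-promoted enolisation should not erode it.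

**Compound list**

1 | 5-methoxybenzene-1,3-diol | COc1cc(O)cc(O)c1 | starting material
2 | 1-methoxy-3,5-bis(methoxymethoxy)benzene | COc1cc(OCOC)cc(OCOC)c1 | intermediate
3 | [4-methoxy-2,6-bis(methoxymethoxy)phenyl]lithium | [Li]c1c(OCOC)cc(OC)cc1OCOC | intermediate
4 | 5-methoxy-1,3-bis(methoxymethoxy)-2-methylbenzene | Cc1c(OCOC)cc(OC)cc1OCOC | intermediate
5 | [6-methoxy-2,4-bis(methoxymethoxy)-3-methylphenyl]lithium | Cc1c(OCOC)cc(OC)c([Li])c1OCOC | intermediate
6 | methyl 6-methoxy-2,4-bis(methoxymethoxy)-3-methylbenzoate | COC(=O)c1c(OCOC)c(C)c(OCOC)cc1OC | intermediate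
7 | methyl 2,4-dihydroxy-6-methoxy-3-methylbenzoate | COC(=O)c1c(O)c(C)c(O)cc1OC | intermediate
8 | methyl 3-acetyl-4,6-dihydroxy-2-methoxy-5-methylbenzoate | COC(=O)c1c(O)c(C)c(O)c(C(C)=O)c1OC | intermediate
9 | methyl 3-formyl-7-hydroxy-5-methoxy-8-methyl-4-oxo-4H-chromene-6-carboxylate | COC(=O)c1c(O)c(C)c2occ(C=O)c(=O)c2c1OC | intermediate
10 | 1-(triphenyl-λ5-phosphanylidene)propan-2-one | CC(=O)C=P(c1ccccc1)(c1ccccc1)c1ccccc1 | starting material
11 | methyl 7-hydroxy-5-methoxy-8-methyl-4-oxo-3-[(1E)-3-oxobut-1-en-1-yl]-4H-chromene-6-carboxylate | COC(=O)c1c(O)c(C)c2occ(/C=C/C(C)=O)c(=O)c2c1OC | intermediate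
12 | phenylboronic acid | OB(O)c1ccccc1 | starting material
13 | methyl 7-hydroxy-5-methoxy-8-methyl-4-oxo-3-[(1S)-3-oxo-1-phenylbutyl]-4H-chromene-6-carboxylate | COC(=O)c1c(O)c(C)c2occ([C@@H](CC(C)=O)c3ccccc3)c(=O)c2c1OC | intermediate
14 | methyl (1R)-6-hydroxy-8-methoxy-5-methyl-3,9-dioxo-1-phenyl-2,3,4,4a,9,9a-hexahydro-1H-xanthene-7-carboxylate (ring-fusion centres 4a and 9a not assigned) | COC(=O)c1c(O)c(C)c2OC3CC(=O)C[C@@H](c4ccccc4)C3C(=O)c2c1OC | intermediate
15 | methyl 2,4-dihydroxy-6-methoxy-3-methyl-5-[(1R,6R)-4-oxo-6-phenylcyclohex-2-ene-1-carbonyl]benzoate | COC(=O)c1c(O)c(C)c(O)c(C(=O)[C@@H]2C=CC(=O)C[C@H]2c2ccccc2)c1OC | intermediate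
16 | methyl 2-methoxy-4,6-bis(methoxymethoxy)-5-methyl-3-[(1R,6R)-4-oxo-6-phenylcyclohex-2-ene-1-carbonyl]benzoate | COC(=O)c1c(OCOC)c(C)c(OCOC)c(C(=O)[C@@H]2C=CC(=O)C[C@H]2c2ccccc2)c1OC | intermediate
17 | lithium enolate of the cyclohexanone (C3=C4–OLi) derived from 16 | COC(=O)c1c(OCOC)c(C)c(OCOC)c(C(=O)[C@@H]2CC=C(O[Li])C[C@H]2c2ccccc2)c1OC | intermediate
18 | methyl 2-methoxy-4,6-bis(methoxymethoxy)-5-methyl-3-[(1R,6R)-6-phenyl-4-(trifluoromethanesulfonyloxy)cyclohex-3-ene-1-carbonyl]benzoate | COC(=O)c1c(OCOC)c(C)c(OCOC)c(C(=O)[C@@H]2CC=C(OS(=O)(=O)C(F)(F)F)C[C@H]2c2ccccc2)c1OC | intermediate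
19 | 5-bromo-2-methylpent-2-ene | CC(C)=CCCBr | starting material
20 | bromo(4-methylpent-3-en-1-yl)zinc | CC(C)=CCC[Zn]Br | intermediate
21 | methyl 2-methoxy-4,6-bis(methoxymethoxy)-5-methyl-3-[(1R,6R)-4-(4-methylpent-3-en-1-yl)-6-phenylcyclohex-3-ene-1-carbonyl]benzoate | COC(=O)c1c(OCOC)c(C)c(OCOC)c(C(=O)[C@@H]2CC=C(CCC=C(C)C)C[C@H]2c2ccccc2)c1OC | intermediate
22 | methyl 2,4-dihydroxy-6-methoxy-3-methyl-5-[(1R,6R)-4-(4-methylpent-3-en-1-yl)-6-phenylcyclohex-3-ene-1-carbonyl]benzoate | COC(=O)c1c(O)c(C)c(O)c(C(=O)[C@@H]2CC=C(CCC=C(C)C)C[C@H]2c2ccccc2)c1OC | target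

**Step count**

Total: 13 steps. Longest linear sequence: 13 steps (1 to 22).

**Steps most likely to fail, with fallbacks**

Step 9. After amine-induced opening of the pyranone, the C2 carbon may be lost by deformylation. The reaction may also stall at the ring-opened enaminone, or the freed phenol may add back to the enone. The fallback sets out from 13 and changes the activation from enamine to an electrophilic benzopyrylium. Internal-quench silylation (LiN(SiMe3)2, Me3SiCl, THF, −78 °C) should give the kinetic silyl enol ether and aryl silyl ether methyl 5-methoxy-8-methyl-4-oxo-3-[(1S)-1-phenyl-3-(trimethylsilyloxy)but-3-en-1-yl]-7-(trimethylsilyloxy)-4H-chromene-6-carboxylate F1. Me3SiOSO2CF3 (0.2 equiv, CH2Cl2, −78 °C) then O-silylates the pyranone carbonyl to a 4-silyloxybenzopyrylium ion, which the tethered silyl enol ether attacks at C2 (intramolecular Mukaiyama–Michael addition). Aqueous work-up gives the tricyclic diketone 14, here isolated. DBU in MeCN at rt then opens it by retro-oxa-Michael elimination, and the route is rejoined at 15.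

Step 11. The basic borohydride may deprotonate C1–H (α to the aryl ketone and vinylogously activated by the enone) instead of transferring hydride, or the enolate may equilibrate before O-sulfonylation. The fallback sets out from 16 and makes the regiodefined enol derivative under neutral conditions. Rhodium-catalysed 1,4-hydrosilylation (RhCl(PPh3)3, Et3SiH, THF, 50 °C) should give the triethylsilyl enol ether methyl 2-methoxy-4,6-bis(methoxymethoxy)-5-methyl-3-[(1R,6R)-6-phenyl-4-(triethylsilyloxy)cyclohex-3-ene-1-carbonyl]benzoate F2. Fluoride-induced desilylation in the presence of the triflimide (CsF, PhNTf2, DME, rt) converts it into the enol triflate, and the route is rejoined at 18.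

Step 6. The second formylation may stay incomplete, and O-formylation or chlorination of the hindered, ester-bearing ketone may compete under the acidic chloroiminium conditions. The fallback sets out from 8 and builds the substituted chromone by an enaminone route. Condensation with Me2NCH(OMe)2 (toluene, 90 °C) should give the enaminone methyl 3-[(2E)-3-(dimethylamino)prop-2-enoyl]-4,6-dihydroxy-2-methoxy-5-methylbenzoate F3. Iodine (CHCl3, rt) induces cyclisation with loss of dimethylamine to the 3-iodochromone methyl 7-hydroxy-3-iodo-5-methoxy-8-methyl-4-oxo-4H-chromene-6-carboxylate F4. A Heck reaction with but-3-en-2-one (Pd(OAc)2, P(o-Tol)3, Et3N, DMF, 80 °C) then gives the (E)-enone, and the route is rejoined at 11, so steps 6 and 7 are replaced.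

**Further compounds**

F1 | step 9 | methyl 5-methoxy-8-methyl-4-oxo-3-[(1S)-1-phenyl-3-(trimethylsilyloxy)but-3-en-1-yl]-7-(trimethylsilyloxy)-4H-chromene-6-carboxylate | COC(=O)c1c(O[Si](C)(C)C)c(C)c2occ([C@@H](CC(=C)O[Si](C)(C)C)c3ccccc3)c(=O)c2c1OC
F2 | step 11 | methyl 2-methoxy-4,6-bis(methoxymethoxy)-5-methyl-3-[(1R,6R)-6-phenyl-4-(triethylsilyloxy)cyclohex-3-ene-1-carbonyl]benzoate | COC(=O)c1c(OCOC)c(C)c(OCOC)c(C(=O)[C@@H]2CC=C(O[Si](CC)(CC)CC)C[C@H]2c2ccccc2)c1OC
F3 | step 6 | methyl 3-[(2E)-3-(dimethylamino)prop-2-enoyl]-4,6-dihydroxy-2-methoxy-5-methylbenzoate | COC(=O)c1c(O)c(C)c(O)c(C(=O)/C=C/N(C)C)c1OC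
F4 | step 6 | methyl 7-hydroxy-3-iodo-5-methoxy-8-methyl-4-oxo-4H-chromene-6-carboxylate | COC(=O)c1c(O)c(C)c2occ(I)c(=O)c2c1OC
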